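Assumption: aldehyde 12 and the zinc reagent 9 (as an ethereal solution) are treated as purchasable catalogue items; the target has no stereocentre, so no configuration has to be set.

## Structural features

The target is an achiral 3-arylcoumarin: a 2H-chromen-2-one (benzene ring A fused to lactone ring C) with a methoxy group at C5 and a free hydroxyl at C7 is joined through the single bond C3–C6' to a 5'-methoxy-2',2'-dimethylchroman (benzene ring B fused to dihydropyran ring D; primed numbers refer to the chroman). There is no stereocentre, so no stereocentres stand next to each other and nothing has to be controlled in that respect. Ring B is a 1,2,3,4-tetrasubstituted benzene in which the benzylic methylene C4' hangs on C4a' between two oxygen-bearing carbons, C8a' (ring oxygen O1') and C5' (methoxy), and the coumarin sits at C6', ortho to the methoxy group and para to O1'. The fragile groups are the lactone (opened by hydroxide or alkoxide, reclosed by acid), the free C7 phenol, the C3=C4 double bond (at risk under hydrogenation) and the tertiary alkyl aryl ether O1'–C2' together with the two aryl methyl ethers (at risk with strong Lewis acids). The real difficulty is regiochemical: the two oxygens flanking C4a' must end up different (one in ring D, one methylated), the two oxygens of ring A must end up different (C5 methylated, C7 free), and the inter-ring bond must be placed at the most crowded CH of ring B. The key step exploits the C4'–C4a' bond with its two oxygenated neighbours C5' and C8a', which is the carbon pattern of 2-methylresorcinol. C4' can therefore be bought as a methyl group, oxidised to the exocyclic methylene of an ortho-quinone methide and joined to C3' and C2' of 2-methylpropene while the phenol oxygen becomes O1'. A bromine placed para to that oxygen before ring D is closed marks C6' for the two-carbon unit that later becomes C3 and C2 of the lactone.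

## Logic of the disconnections

14 to 13: the acetyl C–O bond on the C7 oxygen is cut. The free phenol of ring A would be acylated in the condensation medium in any case, so the acetate is accepted as a protecting group that costs no separate step. Nothing is gained in skeleton. The demand is a cleavage that takes the aryl ester and leaves the lactone, the methyl ethers and ring D alone.

13 to 11 + 12: the lactone bonds O1–C2 and C3=C4 are cut. The cut divides the molecule into two halves of similar size, and 12 already carries the methoxy/hydroxy pattern of ring A, so no late differentiation of two phenols is needed. The target reduces to an arylacetic acid and a catalogue aldehyde. The forward step must condense at a formyl group flanked on both sides by oxygen substituents, with an acid whose methylene sits next to an ortho-methoxy aryl group.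

11 to 10: the ester O–C(CH3)3 bond is cut. The carboxyl group has to be masked during the carbon–carbon coupling, and the tert-butyl ester belongs to an enolate equivalent that does not condense with itself. The demand is an acid cleavage mild enough to spare the tertiary ether of ring D.

10 to 8 + 9: the C6'–CH2 bond is cut. A halogen para to O1' is the natural handle, and the two-carbon unit arrives as the neutral enolate equivalent 9, so no strong base meets the substrate. This leaves 8, which holds rings B and D with every substituent in place. The forward step needs oxidative addition into an electron-rich aryl bromide with an ortho methoxy group, and the bromine must have survived the ring-forming step.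

8 to 5 + 6 (through 7): the bonds C4'–C3' and O1'–C2' are cut in a retro-hetero-[4+2] sense. This removes ring D, the quaternary carbon and both methyl groups at once and leaves C4' as a methyl group on a phenol. One ring and two skeletal bonds are gained, and the precursor is a simple tetrasubstituted benzene plus a C4 gas. The forward step must oxidise 5 at the methyl group to 7 and must capture 7 with an unactivated alkene in the orientation set by polarity. The bromine and the methyl ether must tolerate the anode.

5 to 2 (through 4 and 3): the O–CH3 bond is cut. The two hydroxyls of 2 differ only in their second ortho neighbour (bromine or hydrogen), so the methyl group is delivered by a relay. The unhindered hydroxyl is capped with a bulky silyl group (3), the hindered one is methylated (4), and the silyl group is taken off again (5). The gain is a diol in which no oxygen has yet been differentiated. The demand is a silylation that discriminates by steric crowding, a methylation that leaves the silyl ether intact, and a clean fluoride cleavage.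

2 to 1: the C–Br bond is cut. 1 is twofold-symmetric, so its two ring positions para to a hydroxyl are equivalent and monobromination can give only one constitution. Bromination is therefore placed before methylation, because the mono-methyl ether would offer two doubly activated positions of similar reactivity. The demand is to stop at the monobromide.

## Other disconnections considered

Alternative 1: Ring B is not bought but grown on a finished coumarin by a benzannulation that would deliver 7-(benzyloxy)-3-[2-hydroxy-3-(3-methylbut-3-en-1-yl)-4-(triisopropylsilyloxy)phenyl]-5-methoxycoumarin (A1).

- **Cut:** chroman bonds C4a'–C5', C8'–C8a' and C5'–C6' are removed (C7'–C8' arises in the Wolff shift). This leads back from A1 to the diazo enone 7-(benzyloxy)-3-[(1E)-4-diazo-3-oxobut-1-en-1-yl]-5-methoxycoumarin (A2) and the siloxyalkyne triisopropyl[(5-methylhex-5-en-1-yn-1-yl)oxy]silane (A3).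
- **Forward reaction:** irradiation of A2 would trigger a Wolff rearrangement to a vinylketene. [2+2] addition of A3, four-electron ring opening, six-electron ring closure and tautomerisation would then give A1.
- **In favour:** the two oxygens flanking C4a' are born different (free hydroxyl at C5', silyl ether at C8a'). This is better than the chosen plan, which must create the difference by steric discrimination in step 2. The benzannulation also has firmer precedent as a reaction type than the anodic methide formation of step 5, so on mechanistic security it is the stronger of the two.
- **Against:** the coumarin absorbs light where the diazo ketone is excited, so dimerisation across C3=C4 and E/Z isomerisation of the enone compete. The vinylketene is conjugated with the coumarin double bond, which opens other pericyclic channels. A2 and A3 each need several steps. After A1 there remain methylation of the C5' hydroxyl, desilylation, Markovnikov hydroalkoxylation of the 1,1-disubstituted alkene to close ring D, and a debenzylation that must spare C3=C4.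
- **Comparison:** on structure it solves the substitution of ring B elegantly but postpones ring D and both oxygen substituents. On mechanism it trades one oxidative pericyclic event for a photochemical cascade of four. On step economy it would need roughly twice the operations of the chosen plan.

Alternative 2: The lactone is cut at C4a–C4 and O1–C2 in a Pechmann sense, and the ring closure would deliver 5,7-dihydroxy-3-(5-methoxy-2,2-dimethylchroman-6-yl)coumarin (A4).

- **Cut:** ring A comes from phloroglucinol (A6). C2 to C4 together with rings B and D come from tert-butyl 2-(5-methoxy-2,2-dimethylchroman-6-yl)-3-oxopropanoate (A5), which C-formylation of 10 would provide.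
- **Forward reaction:** under acid, a ring carbon of A6 attacks the protonated formyl group of A5. Transesterification closes the lactone and dehydration gives A4.
- **In favour:** all three ring positions and all three hydroxyls of A6 are equivalent, so only one coumarin can form. A6 is a cheaper ring A source than 12, and on this point the alternative is the better one. The count from 8 to A4 (coupling, formylation, condensation) equals the count from 8 to 14 in the chosen plan.
- **Against:** A4 must be methylated at the C5 hydroxyl while the C7 hydroxyl stays free. The C7 hydroxyl is conjugated with the lactone carbonyl and is the more acidic and more reactive of the two, so the inherent order is the wrong one. A protection at C7, a methylation at C5 and a deprotection would follow, with an open selectivity question in the first of them. Strong acid also meets the nucleophilic ring B and the tertiary ether, and the coumarin mode has to win over the chromone (Simonis) mode.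
- **Comparison:** on structure, the chosen plan buys the oxygen differentiation inside 12 whereas the alternative must create it at the end. Mechanistically the two ring closures (electrophilic substitution on ring A versus aldol condensation at a preformed aldehyde) are classical and of equal standing. The end-game of the alternative is about three operations longer.

Alternative 3: The lactone is cut at C8a–O1, C4a–C4, C3=C4 and O1–C2 in a three-component aryne annulation that would deliver 7-(benzyloxy)-5-methoxy-3-(5-methoxy-2,2-dimethylchroman-6-yl)coumarin (A7).

- **Cut:** ring A comes from the aryne released from 4-(benzyloxy)-2-methoxy-6-(trimethylsilyl)phenyl trifluoromethanesulfonate (A8). C4 comes from N,N-dimethylformamide (A10). C2 and C3 come from methyl 2-(5-methoxy-2,2-dimethylchroman-6-yl)acetate (A9), available from 10 by ester exchange.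
- **Forward reaction:** fluoride sets the aryne free from A8. A10 adds across it with its oxygen on the aryne carbon remote from the methoxy group. The four-membered adduct opens to an iminium-type ortho-quinone methide, which the enolate of A9 captures. Loss of the amine and lactonisation give A7, and debenzylation of A7 would give 14.
- **In favour:** four bonds form in one operation near room temperature without a hot anhydride, so on bond-forming economy per step this is better than step 8. The regiochemistry follows from the methoxy group next to the aryne, and the C7 oxygen is distinguished from the start. Both plans draw rings B and D and the acetate unit from 8, so they are equal in convergence.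
- **Against:** A8 would take about five operations from a simple phenol. The ester enolate is far more basic than the 1,3-dicarbonyl nucleophiles typical of this capture and may add to the aryne directly. The second oxygen substituent on the aryne may blur the regiochemistry. The debenzylation adds a step and must spare C3=C4 if done by hydrogenolysis, or the ethers if done with a Lewis acid.
- **Comparison:** structurally the alternative builds ring A, whereas the chosen plan buys it as 12. Mechanistically it relies on aryne insertion where the chosen plan uses an aldol condensation. It is estimated to be longer by some five operations.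

Key step: step 5

## Route

Step 1
Reactants: 1 2-methylresorcinol (2-methylbenzene-1,3-diol)
Product: 2 4-bromo-2-methylbenzene-1,3-diol
Conditions: NBS (1.0 equiv, in portions), MeCN, −30 → 0 °C
Reagents that add atoms: N-bromosuccinimide, O=C1CCC(=O)N1Br
Why: Electrophilic aromatic bromination; the two positions para to a hydroxyl are equivalent by symmetry, so only one monobromide can form, and one equivalent of reagent at low temperature should hold back the dibromide.

Step 2
Reactants: 2 4-bromo-2-methylbenzene-1,3-diol
Product: 3 6-bromo-2-methyl-3-[(triisopropylsilyl)oxy]phenol
Conditions: i-Pr3SiCl (1.05 equiv), imidazole, DMF, −10 → 0 °C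
Reagents that add atoms: triisopropylsilyl chloride, CC(C)[Si](Cl)(C(C)C)C(C)C
Why: Sterically governed O-silylation; the hydroxyl para to bromine has one ortho neighbour (methyl), the other is flanked by methyl and bromine, and a bulky silyl chloride reacts much more slowly with a phenol substituted at both ortho positions.

Step 3
Reactants: 3 6-bromo-2-methyl-3-[(triisopropylsilyl)oxy]phenol
Product: 4 (4-bromo-3-methoxy-2-methylphenoxy)triisopropylsilane
Conditions: MeI, K2CO3, acetone, 40 °C
Reagents that add atoms: iodomethane, CI
Why: Williamson O-methylation of the remaining, more acidic ortho-bromophenol; dry carbonate in acetone should leave the aryl silyl ether and the aryl bromide untouched.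

Step 4
Reactants: 4 (4-bromo-3-methoxy-2-methylphenoxy)triisopropylsilane
Product: 5 4-bromo-3-methoxy-2-methylphenol
Conditions: Bu4NF, AcOH, THF, 0 °C → rt
Reagents that add atoms: none
Why: Fluoride-induced cleavage of the aryl silyl ether; buffering with acetic acid keeps the freed electron-rich phenol from standing as its phenoxide.

Step 5
Reactants: 5 4-bromo-3-methoxy-2-methylphenol; 6 2-methylpropene (isobutene)
Product: 8 6-bromo-5-methoxy-2,2-dimethylchroman, via ortho-quinone methide 7 (not isolated)
Conditions: controlled-potential electrolysis at the first anodic wave of 5 (carbon-felt anode, platinum cathode, undivided closed cell, ca. 2.2 F/mol), LiClO4 (1.0 M) in MeNO2, AcOH (5 equiv), 6 (20 equiv, condensed in), 0 °C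
Reagents that add atoms: none
Why: Proposed new method: two one-electron oxidations of 5 at the anode with loss of the phenolic proton should give a phenoxonium ion whose charge sits on the methyl-bearing ortho carbon, and loss of a methyl proton then gives ortho-quinone methide 7; the closest known reaction type is the anodic or quinone-mediated oxidation of ortho-alkylphenols with secondary benzylic hydrogens to ortho-quinone methides in LiClO4/MeNO2 followed by [4+2] capture with unactivated alkenes, together with the two-electron oxidation of tocopherol-type ortho-methylphenols by Ag2O, and the extension lies in asking a primary methyl group of a less electron-rich phenol to do the same. The highly polar, weakly nucleophilic electrolyte solution stabilises cationic intermediates and raises the electrophilicity of 7, which is what should allow a simple alkene to serve as the two-electron partner. Ring D closes by an intermolecular inverse-electron-demand hetero-Diels–Alder reaction between the C=C–C=O unit of 7 and the double bond of 6; the cycloaddition is asynchronous, C4'–C3' forming ahead of O1'–C2', and rearomatisation of ring B drives it. No stereocentre is formed because C2' carries two methyl groups. The selectivity needed is regiochemical (2',2'- and not 3',3'-dimethyl) and is secured by polarity: the electrophilic exocyclic CH2 of 7 bonds to the nucleophilic CH2 terminus of 6, so that positive charge develops on the tertiary carbon next to the oxygen that captures it. Site selectivity is built into 5: only one ortho carbon carries an alkyl group, it lies between the two oxygen substituents so the ring cannot form elsewhere, the para position is blocked by bromine, and the C–Br bond should be inert at the potential of the first phenol wave. A low stationary concentration of 5, a large excess of 6 and AcOH as the cathodic proton source are chosen to favour capture of 7 over phenoxyl coupling and to keep the cathode from reducing the solvent.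

Step 6
Reactants: 8 6-bromo-5-methoxy-2,2-dimethylchroman; 9 (2-tert-butoxy-2-oxoethyl)zinc bromide (Reformatsky reagent of tert-butyl bromoacetate, ethereal solution, 1.4 equiv)
Product: 10 tert-butyl 2-(5-methoxy-2,2-dimethylchroman-6-yl)acetate
Conditions: Pd(dba)2 (2 mol%), P(t-Bu)3 (2 mol%), THF, rt → 50 °C
Reagents that add atoms: none
Why: Negishi-type coupling of an aryl bromide with a zinc ester enolate: oxidative addition of C–Br to zerovalent palladium carrying the bulky electron-rich phosphine, transmetalation from zinc and reductive elimination from divalent palladium; the neutral carbon-bound zinc enolate avoids strong base and double arylation, and electron-rich ortho-alkoxy aryl bromides lie within the scope of this coupling.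

Step 7
Reactants: 10 tert-butyl 2-(5-methoxy-2,2-dimethylchroman-6-yl)acetate
Product: 11 2-(5-methoxy-2,2-dimethylchroman-6-yl)acetic acid
Conditions: H3PO4 (85 wt% aq., 5 equiv), toluene, 40 °C
Reagents that add atoms: none
Why: Acid-mediated tert-butyl ester cleavage by alkyl–oxygen fission with loss of isobutene; aqueous H3PO4 is mild enough that the tertiary ether of ring D and the methyl ether should survive and that little free tert-butyl cation is left to alkylate ring B.

Step 8
Reactants: 11 2-(5-methoxy-2,2-dimethylchroman-6-yl)acetic acid; 12 2,4-dihydroxy-6-methoxybenzaldehyde
Product: 14 7-hydroxy-5-methoxy-3-(5-methoxy-2,2-dimethylchroman-6-yl)coumarin, via coumarin 7-acetate 13 (not isolated)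
Conditions: Ac2O, Et3N, 115 °C; evaporate; then HCl (1.25 M in MeOH), 50 °C
Reagents that add atoms: none
Why: Perkin–Oglialoro condensation: the mixed anhydride of 11 acylates the hydroxyl ortho to the formyl group, the amine enolises the resulting aryl ester, and intramolecular aldol condensation with dehydration closes the lactone (O1–C2 and C3=C4) while the para hydroxyl is masked in the flask as acetate 13. Acid-catalysed methanolysis should then remove only the aryl acetate and give target 14, since lactone, methyl ethers and ring D are stable to methanolic HCl.

## Compound list

1 | 2-methylresorcinol (2-methylbenzene-1,3-diol) | Cc1c(O)cccc1O | starting material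
2 | 4-bromo-2-methylbenzene-1,3-diol | Cc1c(O)ccc(Br)c1O | intermediate
3 | 6-bromo-2-methyl-3-[(triisopropylsilyl)oxy]phenol | Cc1c(O[Si](C(C)C)(C(C)C)C(C)C)ccc(Br)c1O | intermediate
4 | (4-bromo-3-methoxy-2-methylphenoxy)triisopropylsilane | Cc1c(O[Si](C(C)C)(C(C)C)C(C)C)ccc(Br)c1OC | intermediate
5 | 4-bromo-3-methoxy-2-methylphenol | Cc1c(O)ccc(Br)c1OC | intermediate
6 | 2-methylpropene (isobutene) | CC(C)=C | starting material
7 | 4-bromo-5-methoxy-6-methylidenecyclohexa-2,4-dien-1-one (ortho-quinone methide, formed in the flask) | C=C1C(=O)C=CC(Br)=C1OC | intermediate
8 | 6-bromo-5-methoxy-2,2-dimethylchroman | COc1c(Br)ccc2OC(C)(C)CCc12 | intermediate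
9 | (2-tert-butoxy-2-oxoethyl)zinc bromide | CC(C)(C)OC(=O)C[Zn]Br | starting material
10 | tert-butyl 2-(5-methoxy-2,2-dimethylchroman-6-yl)acetate | COc1c(CC(=O)OC(C)(C)C)ccc2OC(C)(C)CCc12 | intermediate
11 | 2-(5-methoxy-2,2-dimethylchroman-6-yl)acetic acid | COc1c(CC(=O)O)ccc2OC(C)(C)CCc12 | intermediate
12 | 2,4-dihydroxy-6-methoxybenzaldehyde | COc1cc(O)cc(O)c1C=O | starting material
13 | 5-methoxy-3-(5-methoxy-2,2-dimethylchroman-6-yl)-2-oxo-2H-chromen-7-yl acetate (formed in the flask) | COc1c(-c2cc3c(OC)cc(OC(C)=O)cc3oc2=O)ccc2c1CCC(C)(C)O2 | intermediate
14 | 7-hydroxy-5-methoxy-3-(5-methoxy-2,2-dimethylchroman-6-yl)coumarin | COc1c(-c2cc3c(OC)cc(O)cc3oc2=O)ccc2c1CCC(C)(C)O2 | target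

## Step count and least certain steps

Total step count: 8. Longest linear sequence: 8 steps (1 to 14 through steps 1 to 8); 6, 9 and 12 enter as purchased partners.

**Step 5 (key step, the one step that goes beyond precedent).**
- The phenoxyl radical may couple through the unsubstituted ring carbon ortho to oxygen before the second electron is removed.
- The phenoxonium ion may be captured by 6 at that same carbon in a [3+2] sense instead of losing a methyl proton. The methoxy group is meta to the phenol oxygen and does not stabilise the cation, and a primary C–H is lost less readily than the secondary ones of the precedents.
- Acid generated at the anode may oligomerise 6.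
- The electron-rich product may be oxidised further.
- The perchlorate–nitromethane electrolyte is an energetic mixture and would be handled on small scale behind a shield.

Fallback with known chemistry, from 5 back to 8: acetylation (Ac2O, pyridine) should give 4-bromo-3-methoxy-2-methylphenyl acetate F1. Wohl–Ziegler bromination of the flanked methyl group (NBS, AIBN, PhCF3, reflux) should give 4-bromo-2-(bromomethyl)-3-methoxyphenyl acetate F2. K2CO3 in MeOH at 0 °C (acetate methanolysis, 1,4-elimination of bromide, addition of methanol to the methide) should give 4-bromo-3-methoxy-2-(methoxymethyl)phenol F3. Heating F3 with a large excess of 6 in toluene in a pressure vessel at about 180 °C should regenerate 7 by thermal loss of methanol and deliver 8 by the classical thermal [4+2] addition of ortho-quinone methides to alkenes. This costs three more operations.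

**Step 2.** Site selectivity may be lost: silylation at the hydroxyl next to bromine (favoured by its higher acidity) or double silylation would, after step 3, put the methyl ether on the wrong oxygen. The constitution of 4 would be checked by NOE between the OCH3 and the ring protons before going on.

Fallback from 1, coming back at 4, with the order of events reversed: statistical mono-O-methylation of 1 (MeI, 1.0 equiv, K2CO3, acetone; no regiochemical question because 1 is symmetric) should give 3-methoxy-2-methylphenol F4. Silylation (i-Pr3SiCl, imidazole, DMF) should give triisopropyl(3-methoxy-2-methylphenoxy)silane F5. Bromination (NBS, MeCN, 0 °C) is expected to go para to the silyloxy group, because the bulky silyl ether shields its own ortho position while the competing position is flanked only by the small methoxy group, and so to give 4.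

**Step 6.** Oxidative addition at the electron-rich bromide next to a methoxy group may be slow, so that protodebromination or decay of the zinc enolate takes over.

Fallback from 8, coming back at 11 and bypassing 10 and step 7: bromine–lithium exchange (n-BuLi, THF, −78 °C) and opening of oxirane (BF3·OEt2) should give 2-(5-methoxy-2,2-dimethylchroman-6-yl)ethanol F6. Oxidation of the primary alcohol (PhI(OAc)2, TEMPO cat., MeCN/H2O) should give 11.

**Step 8.** The sequence may stall at the O-acylated aldehyde because ring closure at a formyl group flanked by two oxygen substituents is slow, and the activated arylacetic acid may condense with itself at 115 °C.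

Fallback from 10 and 12, coming back at 14, using a preformed enolate instead of the anhydride medium: 12 is protected (NaH, MeOCH2Cl, DMF, 0 °C) as 2-methoxy-4,6-bis(methoxymethoxy)benzaldehyde F7. The lithium enolate of 10 (LiN(i-Pr)2, THF, −78 °C) is added to F7 to give the aldol tert-butyl 3-hydroxy-3-[2-methoxy-4,6-bis(methoxymethoxy)phenyl]-2-(5-methoxy-2,2-dimethylchroman-6-yl)propanoate F8 as a mixture of diastereomers. Methanolic HCl at 60 °C should then remove both acetals, close the lactone and dehydrate to 14; the two stereocentres of F8 disappear in the dehydration.

## Further compounds

F1 | step 5 | 4-bromo-3-methoxy-2-methylphenyl acetate | CC(=O)Oc1ccc(Br)c(OC)c1C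
F2 | step 5 | 4-bromo-2-(bromomethyl)-3-methoxyphenyl acetate | CC(=O)Oc1ccc(Br)c(OC)c1CBr
F3 | step 5 | 4-bromo-3-methoxy-2-(methoxymethyl)phenol | COCc1c(O)ccc(Br)c1OC
F4 | step 2 | 3-methoxy-2-methylphenol | Cc1c(O)cccc1OC
F5 | step 2 | triisopropyl(3-methoxy-2-methylphenoxy)silane | Cc1c(O[Si](C(C)C)(C(C)C)C(C)C)cccc1OC
F6 | step 6 | 2-(5-methoxy-2,2-dimethylchroman-6-yl)ethanol | COc1c(CCO)ccc2OC(C)(C)CCc12
F7 | step 8 | 2-methoxy-4,6-bis(methoxymethoxy)benzaldehyde | COCOc1cc(OC)c(C=O)c(OCOC)c1
F8 | step 8 | tert-butyl 3-hydroxy-3-[2-methoxy-4,6-bis(methoxymethoxy)phenyl]-2-(5-methoxy-2,2-dimethylchroman-6-yl)propanoate (mixture of diastereomers) | COCOc1cc(OC)c(C(O)C(C(=O)OC(C)(C)C)c2ccc3OC(C)(C)CCc3c2OC)c(OCOC)c1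
A1 | alternative 1 | 7-(benzyloxy)-3-[2-hydroxy-3-(3-methylbut-3-en-1-yl)-4-(triisopropylsilyloxy)phenyl]-5-methoxycoumarin | Oc1c(CCC(C)=C)c(O[Si](C(C)C)(C(C)C)C(C)C)ccc1-c1cc2c(OC)cc(OCc3ccccc3)cc2oc1=O
A2 | alternative 1 | 7-(benzyloxy)-3-[(1E)-4-diazo-3-oxobut-1-en-1-yl]-5-methoxycoumarin | COc1cc(OCc2ccccc2)cc2oc(=O)c(/C=C/C(=O)C=[N+]=[N-])cc12
A3 | alternative 1 | triisopropyl[(5-methylhex-5-en-1-yn-1-yl)oxy]silane | C=C(C)CCC#CO[Si](C(C)C)(C(C)C)C(C)C
A4 | alternative 2 | 5,7-dihydroxy-3-(5-methoxy-2,2-dimethylchroman-6-yl)coumarin | COc1c(-c2cc3c(O)cc(O)cc3oc2=O)ccc2c1CCC(C)(C)O2
A5 | alternative 2 | tert-butyl 2-(5-methoxy-2,2-dimethylchroman-6-yl)-3-oxopropanoate | CC(C)(C)OC(=O)C(C=O)c1ccc2OC(C)(C)CCc2c1OC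
A6 | alternative 2 | phloroglucinol (benzene-1,3,5-triol) | Oc1cc(O)cc(O)c1
A7 | alternative 3 | 7-(benzyloxy)-5-methoxy-3-(5-methoxy-2,2-dimethylchroman-6-yl)coumarin | COc1c(-c2cc3c(OC)cc(OCc4ccccc4)cc3oc2=O)ccc2c1CCC(C)(C)O2
A8 | alternative 3 | 4-(benzyloxy)-2-methoxy-6-(trimethylsilyl)phenyl trifluoromethanesulfonate | COc1cc(OCc2ccccc2)cc([Si](C)(C)C)c1OS(=O)(=O)C(F)(F)F
A9 | alternative 3 | methyl 2-(5-methoxy-2,2-dimethylchroman-6-yl)acetate | COC(=O)Cc1ccc2OC(C)(C)CCc2c1OC
A10 | alternative 3 | N,N-dimethylformamide | CN(C)C=O
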